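Everything rests on cutting the bond between ring carbon C6, the only unsubstituted position ortho to the phenolic oxygen on C1, and the allylic methylene C1' of the dihydroxylated geranylgeranyl chain. The key step joins the complete C20 chain, carried as its (2'E)-allylic bromide with both carbinol centres set, to the unprotected phenol: bromine–lithium exchange on 2-bromo-4-methoxy-6-methylphenol gives an O,C-dilithio species whose aryl carbon, after transfer to copper, displaces the primary bromide at C1'. It exploits the hydroxyl-directed access to C6 and the fully substituted C3', which blocks γ-attack and preserves the alkene geometry. The chain comes from geranyl acetate; one chiral phosphoric acid sets both carbinols and a carboalumination the 2'E alkene.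

Key step: step 10

Remark on the chemistry: the target is read as the (5'R,12'R)-diol with 2'E, 6'E and 10'E alkenes (ring: C1 OH, C2 methyl, C4 methoxy, C6 chain; chain atoms C1' to C16' counted from the benzylic carbon). Geranyl acetate, 4-methoxy-2-methylphenol and the two pinacol boronates are taken as purchased.

Step 1
Reactants: 1 geranyl acetate
Product: 3 (2E,6E)-3,7-dimethyl-8-oxoocta-2,6-dien-1-yl acetate, via hydroxy acetate 2 (not isolated)
Conditions: SeO2 (0.3 equiv), t-BuOOH (3 equiv), salicylic acid (0.1 equiv), CH2Cl2, rt; filtration, then MnO2 (excess), CH2Cl2, rt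
Reagents that add atoms: selenium dioxide, O=[Se]=O; tert-butyl hydroperoxide, CC(C)(C)OO
Why: Riley allylic oxidation (ene reaction, then [2,3]-sigmatropic shift) attacks only the (E)-methyl of the electron-rich terminal alkene because the C2=C3 alkene is deactivated by the allylic acetate, and MnO2 takes the resulting mixture of allylic alcohol 2 and enal on to the (E)-enal.

Step 2
Reactants: 3 (2E,6E)-3,7-dimethyl-8-oxoocta-2,6-dien-1-yl acetate
Product: 5 (2E,6E,8R)-3,7-dimethylundeca-2,6,10-triene-1,8-diol, via borate ester 4 (not isolated)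
Conditions: allylboronic acid pinacol ester (1.3 equiv), (R)-TRIP [(R)-3,3'-bis(2,4,6-triisopropylphenyl)-1,1'-binaphthyl-2,2'-diyl hydrogen phosphate] (5 mol%), toluene, −30 °C; then K2CO3, MeOH, rt
Reagents that add atoms: allylboronic acid pinacol ester, C=CCB1OC(C)(C)C(C)(C)O1
Why: Chiral-phosphoric-acid-catalysed allylboration through a closed chair transition state, in which the (R)-acid is hydrogen-bonded to the pseudo-axial boronate oxygen and the formyl hydrogen, should expose the Re face of the α-methyl enal and set the 8R carbinol (C12' of the target), after which methanolysis cleaves both the borate and the acetate.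

Step 3
Reactants: 5 (2E,6E,8R)-3,7-dimethylundeca-2,6,10-triene-1,8-diol
Product: 6 (2E,6E,8R)-3,7,11-trimethyldodeca-2,6,10-triene-1,8-diol
Conditions: 2-methyl-2-butene (large excess), second-generation Grubbs catalyst (3 mol%), CH2Cl2, rt
Reagents that add atoms: 2-methyl-2-butene, CC=C(C)C
Why: Olefin cross-metathesis exchanges the methylene of the only monosubstituted alkene for an isopropylidene group, the trisubstituted alkenes and free hydroxyls being inert to the ruthenium carbene under these conditions.

Step 4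
Reactants: 6 (2E,6E,8R)-3,7,11-trimethyldodeca-2,6,10-triene-1,8-diol
Product: 7 (2E,6E,8R)-8-hydroxy-3,7,11-trimethyldodeca-2,6,10-trienal
Conditions: TEMPO (0.1 equiv), PhI(OAc)2 (1.1 equiv), CH2Cl2, 0 °C to rt
Reagents that add atoms: none
Why: Oxoammonium (TEMPO) oxidation is strongly selective for the unhindered primary allylic alcohol over the hindered secondary C8 carbinol and leaves the 2E geometry untouched.

Step 5
Reactants: 7 (2E,6E,8R)-8-hydroxy-3,7,11-trimethyldodeca-2,6,10-trienal
Product: 9 (4R,5E,9E,11R)-6,10,14-trimethylpentadeca-5,9,13-trien-1-yne-4,11-diol, via borate ester 8 (not isolated)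
Conditions: allenylboronic acid pinacol ester (1.5 equiv), (R)-TRIP (10 mol%), 4 Å molecular sieves, toluene, 0 °C; then MeOH, rt
Reagents that add atoms: allenylboronic acid pinacol ester, C=C=CB1OC(C)(C)C(C)(C)O1
Why: Chiral-phosphoric-acid-catalysed propargylation, in which the allenylboronate adds through its γ-carbon (SE2') in the same hydrogen-bonded chair transition state as in step 2, should again deliver carbon to the Re face of the enal and set the 4R carbinol (C5' of the target) independently of the remote C11 centre.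

Step 6
Reactants: 9 (4R,5E,9E,11R)-6,10,14-trimethylpentadeca-5,9,13-trien-1-yne-4,11-diol
Product: 10 (4R,5E,9E,11R)-4,11-bis[(tert-butyldimethylsilyl)oxy]-6,10,14-trimethylpentadeca-5,9,13-trien-1-yne
Conditions: TBSOTf (2.5 equiv), 2,6-lutidine (4 equiv), CH2Cl2, −78 to 0 °C
Reagents that add atoms: tert-butyldimethylsilyl triflate, CC(C)(C)[Si](C)(C)OS(=O)(=O)C(F)(F)F
Why: Silylation with the reactive triflate protects both secondary carbinols, including the hindered C11 hydroxyl, as ethers that tolerate the organoaluminium, organolithium and organocopper reagents to come.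

Step 7
Reactants: 10 (4R,5E,9E,11R)-4,11-bis[(tert-butyldimethylsilyl)oxy]-6,10,14-trimethylpentadeca-5,9,13-trien-1-yne
Product: 13 (2E,5R,6E,10E,12R)-5,12-bis[(tert-butyldimethylsilyl)oxy]-3,7,11,15-tetramethylhexadeca-2,6,10,14-tetraen-1-ol, via alkenylalane 11 (not isolated), via lithium alanate 12 (not isolated)
Conditions: AlMe3 (3 equiv), Cp2ZrCl2 (0.25 equiv), CH2Cl2, 0 °C to rt; volatiles removed under vacuum; THF, n-BuLi (1.1 equiv), −78 °C; (CH2O)n (excess), −78 °C to rt; aqueous KNaC4H4O6 (potassium sodium tartrate)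
Reagents that add atoms: trimethylaluminium, C[Al](C)C; paraformaldehyde (as formaldehyde), C=O
Why: Negishi zirconium-catalysed carboalumination adds methyl and aluminium syn across the terminal alkyne with aluminium on the terminal carbon, and the derived alanate is hydroxymethylated with retention, which fixes the 2E trisubstituted alkene.

Step 8
Reactants: 13 (2E,5R,6E,10E,12R)-5,12-bis[(tert-butyldimethylsilyl)oxy]-3,7,11,15-tetramethylhexadeca-2,6,10,14-tetraen-1-ol
Product: 14 (2E,5R,6E,10E,12R)-1-bromo-5,12-bis[(tert-butyldimethylsilyl)oxy]-3,7,11,15-tetramethylhexadeca-2,6,10,14-tetraene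
Conditions: CBr4 (1.3 equiv), PPh3 (1.4 equiv), 2,6-lutidine (0.5 equiv), CH2Cl2, −20 to 0 °C; used at once
Reagents that add atoms: carbon tetrabromide, BrC(Br)(Br)Br
Why: Appel bromination converts the primary allylic alcohol into the bromide by SN2 displacement of the alkoxyphosphonium ion under near-neutral conditions, without allylic transposition or loss of the E geometry.

Step 9
Reactants: 15 4-methoxy-2-methylphenol
Product: 16 2-bromo-4-methoxy-6-methylphenol
Conditions: NBS (1.0 equiv), i-Pr2NH (0.1 equiv), CH2Cl2, 0 °C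
Reagents that add atoms: N-bromosuccinimide, O=C1CCC(=O)N1Br
Why: Amine-catalysed electrophilic aromatic bromination is directed by hydrogen bonding to the phenolic hydroxyl to its only free ortho carbon, C6, the other ortho and the para position being blocked by methyl and methoxy.

Step 10
Reactants: 16 2-bromo-4-methoxy-6-methylphenol; 14 (2E,5R,6E,10E,12R)-1-bromo-5,12-bis[(tert-butyldimethylsilyl)oxy]-3,7,11,15-tetramethylhexadeca-2,6,10,14-tetraene
Product: 19 2-[(2E,5R,6E,10E,12R)-5,12-bis[(tert-butyldimethylsilyl)oxy]-3,7,11,15-tetramethylhexadeca-2,6,10,14-tetraen-1-yl]-4-methoxy-6-methylphenol, via dilithio phenoxide 17 (not isolated), via arylcopper 18 (not isolated)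
Conditions: 16 (2.0 equiv), t-BuLi (6.1 equiv), THF, −78 °C; CuBr·SMe2 (2.0 equiv), −78 to −40 °C; 14 (1.0 equiv), −78 to 0 °C; aqueous NH4Cl
Reagents that add atoms: none
Why: Deprotonation of the hydroxyl and bromine–lithium exchange turn 16 into the C6-lithiated lithium phenoxide 17, transmetalation gives the monovalent arylcopper 18, and this attacks the primary allylic bromide 14 at C1' (oxidative addition to a σ-allyl trivalent copper species, then reductive elimination) to forge the C6–C1' bond. The closest known reaction type is the copper-mediated coupling of ortho-lithiated phenol derivatives with prenyl-type bromides used for ortho-prenylation. No ring is closed and no stereocentre is created; the C5' and C12' silyl ethers are remote from the reacting carbon and are carried through unchanged. The step needs C- over O-allylation, α (SN2) over γ (SN2') attack and retention of the 2'E alkene. The ring site is fixed by the bromine of step 9 and the carbon–copper bond is far more nucleophilic toward the bromide than the aggregated lithium phenoxide oxygen at −78 to 0 °C, while the fully substituted γ-carbon C3' (methyl and C4') steers the soft arylcopper to the unhindered C1'. Because bond formation at C1' should be faster than any η1/η3 isomerisation of the allylcopper intermediate, the E geometry set in step 7 is expected to be retained.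

Step 11
Reactants: 19 2-[(2E,5R,6E,10E,12R)-5,12-bis[(tert-butyldimethylsilyl)oxy]-3,7,11,15-tetramethylhexadeca-2,6,10,14-tetraen-1-yl]-4-methoxy-6-methylphenol
Product: 20 2-[(2E,5R,6E,10E,12R)-5,12-dihydroxy-3,7,11,15-tetramethylhexadeca-2,6,10,14-tetraen-1-yl]-4-methoxy-6-methylphenol
Conditions: Bu4NF (4 equiv), AcOH (4 equiv), THF, rt to 40 °C, argon
Reagents that add atoms: none
Why: Fluoride-mediated desilylation, buffered with acetic acid to spare the electron-rich phenol, frees both secondary allylic alcohols without touching the stereocentres or the alkenes.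

Compound list
1 | geranyl acetate, (2E)-3,7-dimethylocta-2,6-dien-1-yl acetate | CC(=O)OC/C=C(\C)CCC=C(C)C | starting material
2 | (2E,6E)-8-hydroxy-3,7-dimethylocta-2,6-dien-1-yl acetate | CC(=O)OC/C=C(\C)CC/C=C(\C)CO | intermediate (not isolated)
3 | (2E,6E)-3,7-dimethyl-8-oxoocta-2,6-dien-1-yl acetate | CC(=O)OC/C=C(\C)CC/C=C(\C)C=O | intermediate
4 | (2E,6E,8R)-3,7-dimethyl-8-[(4,4,5,5-tetramethyl-1,3,2-dioxaborolan-2-yl)oxy]undeca-2,6,10-trien-1-yl acetate | CC(=O)OC/C=C(\C)CC/C=C(\C)[C@H](OB1OC(C)(C)C(C)(C)O1)CC=C | intermediate (not isolated)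
5 | (2E,6E,8R)-3,7-dimethylundeca-2,6,10-triene-1,8-diol | OC/C=C(\C)CC/C=C(\C)[C@H](O)CC=C | intermediate
6 | (2E,6E,8R)-3,7,11-trimethyldodeca-2,6,10-triene-1,8-diol | OC/C=C(\C)CC/C=C(\C)[C@H](O)CC=C(C)C | intermediate
7 | (2E,6E,8R)-8-hydroxy-3,7,11-trimethyldodeca-2,6,10-trienal | O=C/C=C(\C)CC/C=C(\C)[C@H](O)CC=C(C)C | intermediate
8 | (4R,5E,9E,11R)-6,10,14-trimethyl-4-[(4,4,5,5-tetramethyl-1,3,2-dioxaborolan-2-yl)oxy]pentadeca-5,9,13-trien-1-yn-11-ol | C#CC[C@@H](OB1OC(C)(C)C(C)(C)O1)/C=C(\C)CC/C=C(\C)[C@H](O)CC=C(C)C | intermediate (not isolated)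
9 | (4R,5E,9E,11R)-6,10,14-trimethylpentadeca-5,9,13-trien-1-yne-4,11-diol | C#CC[C@@H](O)/C=C(\C)CC/C=C(\C)[C@H](O)CC=C(C)C | intermediate
10 | (4R,5E,9E,11R)-4,11-bis[(tert-butyldimethylsilyl)oxy]-6,10,14-trimethylpentadeca-5,9,13-trien-1-yne | C#CC[C@@H](O[Si](C)(C)C(C)(C)C)/C=C(\C)CC/C=C(\C)[C@H](O[Si](C)(C)C(C)(C)C)CC=C(C)C | intermediate
11 | (E)-alkenyl(dimethyl)alane from syn-methylalumination of 10 (aluminium on the former terminal alkyne carbon, cis to the new methyl) | C[Al](C)/C=C(\C)C[C@@H](O[Si](C)(C)C(C)(C)C)/C=C(\C)CC/C=C(\C)[C@H](O[Si](C)(C)C(C)(C)C)CC=C(C)C | intermediate (not isolated)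
12 | lithium butyl(dimethyl)alanate of 11 | [Li+].CCCC[Al-](C)(C)/C=C(\C)C[C@@H](O[Si](C)(C)C(C)(C)C)/C=C(\C)CC/C=C(\C)[C@H](O[Si](C)(C)C(C)(C)C)CC=C(C)C | intermediate (not isolated)
13 | (2E,5R,6E,10E,12R)-5,12-bis[(tert-butyldimethylsilyl)oxy]-3,7,11,15-tetramethylhexadeca-2,6,10,14-tetraen-1-ol | OC/C=C(\C)C[C@@H](O[Si](C)(C)C(C)(C)C)/C=C(\C)CC/C=C(\C)[C@H](O[Si](C)(C)C(C)(C)C)CC=C(C)C | intermediate
14 | (2E,5R,6E,10E,12R)-1-bromo-5,12-bis[(tert-butyldimethylsilyl)oxy]-3,7,11,15-tetramethylhexadeca-2,6,10,14-tetraene | BrC/C=C(\C)C[C@@H](O[Si](C)(C)C(C)(C)C)/C=C(\C)CC/C=C(\C)[C@H](O[Si](C)(C)C(C)(C)C)CC=C(C)C | intermediate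
15 | 4-methoxy-2-methylphenol | COc1ccc(O)c(C)c1 | starting material
16 | 2-bromo-4-methoxy-6-methylphenol | COc1cc(C)c(O)c(Br)c1 | intermediate
17 | lithium 2-lithio-4-methoxy-6-methylphenoxide | COc1cc(C)c(O[Li])c([Li])c1 | intermediate (not isolated)
18 | lithium 2-cuprio-4-methoxy-6-methylphenoxide (monovalent arylcopper) | COc1cc(C)c(O[Li])c([Cu])c1 | intermediate (not isolated)
19 | 2-[(2E,5R,6E,10E,12R)-5,12-bis[(tert-butyldimethylsilyl)oxy]-3,7,11,15-tetramethylhexadeca-2,6,10,14-tetraen-1-yl]-4-methoxy-6-methylphenol | COc1cc(C)c(O)c(C/C=C(\C)C[C@@H](O[Si](C)(C)C(C)(C)C)/C=C(\C)CC/C=C(\C)[C@H](O[Si](C)(C)C(C)(C)C)CC=C(C)C)c1 | intermediate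
20 | 2-[(2E,5R,6E,10E,12R)-5,12-dihydroxy-3,7,11,15-tetramethylhexadeca-2,6,10,14-tetraen-1-yl]-4-methoxy-6-methylphenol | COc1cc(C)c(O)c(C/C=C(\C)C[C@@H](O)/C=C(\C)CC/C=C(\C)[C@H](O)CC=C(C)C)c1 | target

Total step count: 11. Longest linear sequence: 10 steps (steps 1 to 8, 10 and 11, from geranyl acetate).

Steps most likely to fail

Step 10 (key step). The coupling may suffer from attack at the γ-carbon (SN2'), from halogen–metal exchange between the aryl metal and the allylic bromide followed by homocoupling, or from sluggish transmetalation of the aggregated dilithio phenoxide. The fallback moves the union to a palladium π-allyl manifold and sets out from alcohol 13 and bromophenol 16. ClCO2Me and pyridine would turn 13 into the allylic methyl carbonate F1. TBSCl and imidazole would turn 16 into the aryl silyl ether F2, and Miyaura borylation (B2pin2, Pd(dppf)Cl2, KOAc, dioxane, 80 °C) would give the aryl pinacolboronate F3. Suzuki–Miyaura allyl–aryl coupling of F1 and F3 (Pd(PPh3)4, THF, 60 °C) proceeds by decarboxylative ionisation to the π-allyl complex, transmetalation promoted by the liberated methoxide, and reductive elimination at the unsubstituted allyl terminus. It should give the tris-silyl ether F4 with the E geometry retained. The fluoride conditions of step 11 would then remove all three silyl groups and return to target 20.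

Step 7. The Lewis-acidic aluminium–zirconium mixture may ionise the allylic silyl ethers or deprotonate the terminal alkyne, and capture of the alkenyl metal by formaldehyde may be incomplete. The fallback sets out from alkyne 10. Copper-catalysed methylboration (CuCl, Xantphos, NaOt-Bu, B2pin2, MeI, THF, rt) would add boron and methyl syn across the alkyne to give the (E)-alkenyl pinacolboronate F5. Matteson homologation (BrCH2Cl, n-BuLi, THF, −78 °C to rt) would insert the C1' methylene with retention to give the allyl pinacolboronate F6. Oxidation (NaBO3·4H2O, THF/water) would return to alcohol 13 without allylic transposition.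

Step 5. Facial discrimination on the β,β-disubstituted enal may be insufficient, which would give C4 epimers that are hard to separate because the two centres are remote; acid-promoted E/Z isomerisation of the enal before addition is a second risk. The fallback sets out from hydroxy enal 7 and replaces catalyst control by enzymatic resolution. A zinc Barbier propargylation (propargyl bromide, Zn, THF/aqueous NH4Cl) would give the C4-epimeric diol mixture F7. Acylation with vinyl acetate catalysed by Candida antarctica lipase B is expected to acetylate the (4R)-carbinol faster and give, after chromatography, the (4R)-acetate F8. Methanolysis (K2CO3, MeOH), which also undoes any acetylation of the hindered C11 hydroxyl, would return to diol 9.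

Further compounds
F1 | step 10 | (2E,5R,6E,10E,12R)-5,12-bis[(tert-butyldimethylsilyl)oxy]-3,7,11,15-tetramethylhexadeca-2,6,10,14-tetraen-1-yl methyl carbonate | COC(=O)OC/C=C(\C)C[C@@H](O[Si](C)(C)C(C)(C)C)/C=C(\C)CC/C=C(\C)[C@H](O[Si](C)(C)C(C)(C)C)CC=C(C)C
F2 | step 10 | (2-bromo-4-methoxy-6-methylphenoxy)(tert-butyl)dimethylsilane | COc1cc(C)c(O[Si](C)(C)C(C)(C)C)c(Br)c1
F3 | step 10 | tert-butyl[4-methoxy-2-methyl-6-(4,4,5,5-tetramethyl-1,3,2-dioxaborolan-2-yl)phenoxy]dimethylsilane | COc1cc(C)c(O[Si](C)(C)C(C)(C)C)c(B2OC(C)(C)C(C)(C)O2)c1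
F4 | step 10 | tert-butyl{2-[(2E,5R,6E,10E,12R)-5,12-bis[(tert-butyldimethylsilyl)oxy]-3,7,11,15-tetramethylhexadeca-2,6,10,14-tetraen-1-yl]-4-methoxy-6-methylphenoxy}dimethylsilane | COc1cc(C)c(O[Si](C)(C)C(C)(C)C)c(C/C=C(\C)C[C@@H](O[Si](C)(C)C(C)(C)C)/C=C(\C)CC/C=C(\C)[C@H](O[Si](C)(C)C(C)(C)C)CC=C(C)C)c1
F5 | step 7 | 2-[(1E,4R,5E,9E,11R)-4,11-bis[(tert-butyldimethylsilyl)oxy]-2,6,10,14-tetramethylpentadeca-1,5,9,13-tetraen-1-yl]-4,4,5,5-tetramethyl-1,3,2-dioxaborolane | CC1(C)OB(/C=C(\C)C[C@@H](O[Si](C)(C)C(C)(C)C)/C=C(\C)CC/C=C(\C)[C@H](O[Si](C)(C)C(C)(C)C)CC=C(C)C)OC1(C)C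
F6 | step 7 | 2-[(2E,5R,6E,10E,12R)-5,12-bis[(tert-butyldimethylsilyl)oxy]-3,7,11,15-tetramethylhexadeca-2,6,10,14-tetraen-1-yl]-4,4,5,5-tetramethyl-1,3,2-dioxaborolane | CC1(C)OB(C/C=C(\C)C[C@@H](O[Si](C)(C)C(C)(C)C)/C=C(\C)CC/C=C(\C)[C@H](O[Si](C)(C)C(C)(C)C)CC=C(C)C)OC1(C)C
F7 | step 5 | (5E,9E,11R)-6,10,14-trimethylpentadeca-5,9,13-trien-1-yne-4,11-diol as the mixture of C4 epimers | C#CCC(O)/C=C(\C)CC/C=C(\C)[C@H](O)CC=C(C)C
F8 | step 5 | (4R,5E,9E,11R)-11-hydroxy-6,10,14-trimethylpentadeca-5,9,13-trien-1-yn-4-yl acetate | C#CC[C@@H](OC(C)=O)/C=C(\C)CC/C=C(\C)[C@H](O)CC=C(C)C
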